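## Retrosynthetic overview

1. **Feature.** The two benzene rings are joined only by a benzyl ester. Its carbonyl carbon sits on C1 of ring A (the formyl ring), between C2–O and C6–CH3, and its alkyl oxygen is bound to the CH2 on C6' of ring B (the benzoic acid ring). Ring A without that carbon is atranol, whose mirror plane through C–CHO and C–CH3 makes the two free ring C–H positions identical, each ortho to an oxygen.
2. **Key disconnection.** The ring A C1–C(=O) bond and the O–CH2 bond are cut together. This gives an aryllithium from MOM/dioxolane-protected atranol, CO2 as a one-carbon linchpin, and a ring B benzylic bromide carrying its own carboxyl as an allyl ester.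
3. **Ring B bromide.** The carboxyl carbon of 3,5-dihydroxy-4-methylbenzoic acid is reduced to the future CH2. A first ortho-lithiation/CO2 capture installs the C1' carboxyl, purified as the phthalide. Lactone opening, carboxylate allylation and Appel bromination follow.
4. **Rings.** Both benzene rings are bought and no ring of the target is formed. The only rings made are temporary: first the phthalide lactone (step 3, opened in step 4), then the dioxolane (step 7, removed in step 10).
5. **End game.** Zerovalent palladium cleaves the allyl ester while the aldehyde is still masked. One mild aqueous-acid hydrolysis then removes the four MOM ethers and the dioxolane.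

Key step: step 8

Assumption: atranol and 3,5-dihydroxy-4-methylbenzoic acid are taken as catalogue chemicals, and the target has no stereocentre, so no stereocontrol is required.

## Route

Step 1
Reactants: 1 3,5-dihydroxy-4-methylbenzoic acid
Product: 2 methoxymethyl 3,5-bis(methoxymethoxy)-4-methylbenzoate
Conditions: MOMCl (3.6 equiv), i-Pr2NEt (4.5 equiv), CH2Cl2/DMF, 0 °C to rt
Reagents that add atoms: chloromethyl methyl ether (MOMCl), COCCl
Why: Williamson-type O-alkylation by the very reactive α-chloro ether caps both phenols and the carboxyl group in one operation, and the MOM ester serves the following hydride reduction as well as a methyl ester would.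

Step 2
Reactants: 2 methoxymethyl 3,5-bis(methoxymethoxy)-4-methylbenzoate
Product: 3 [3,5-bis(methoxymethoxy)-4-methylphenyl]methanol
Conditions: LiAlH4, THF, 0 °C; H2O, aq NaOH work-up
Reagents that add atoms: none
Why: Hydride reduction of an ester to the primary alcohol turns the original carboxyl carbon into the future benzylic CH2 of ring B, and aryl MOM ethers are inert to LiAlH4.

Step 3
Reactants: 3 [3,5-bis(methoxymethoxy)-4-methylphenyl]methanol; 4 carbon dioxide
Product: 7 5,7-bis(methoxymethoxy)-6-methyl-2-benzofuran-1(3H)-one (the ring B phthalide), via lithiated lithium alkoxide 5 (not isolated), via hydroxy acid 6 (not isolated)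
Conditions: n-BuLi (2.3 equiv), TMEDA (2.3 equiv), THF, 0 °C, 2 h; CO2 (g), −78 °C to rt; cold 1 M HCl to pH 3, EtOAc, rt
Reagents that add atoms: carbon dioxide 4, O=C=O
Why: In this directed ortho-metalation the CH2OLi arm and the adjacent OMOM group cooperate on the only kind of ring C–H left (two equivalent positions, the third site being blocked by methyl), and after carboxylation the 2-(hydroxymethyl)benzoic acid lactonises spontaneously on acidification to a stable, easily purified phthalide.

Step 4
Reactants: 7 5,7-bis(methoxymethoxy)-6-methyl-2-benzofuran-1(3H)-one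
Product: 9 prop-2-enyl 6-(hydroxymethyl)-2,4-bis(methoxymethoxy)-3-methylbenzoate, via potassium carboxylate 8 (not isolated)
Conditions: KOH (1.0 equiv), THF/H2O, 50 °C; evaporate, toluene azeotrope; allyl bromide (1.1 equiv), DMF, 0 °C to rt; neutral work-up
Reagents that add atoms: potassium hydroxide, [K+].[OH-]; allyl bromide, C=CCBr
Why: Lactone saponification followed by SN2 O-alkylation of the dry carboxylate gives the open hydroxy ester, and using exactly one equivalent of KOH leaves no free base to catalyse re-closure.

Step 5
Reactants: 9 prop-2-enyl 6-(hydroxymethyl)-2,4-bis(methoxymethoxy)-3-methylbenzoate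
Product: 10 prop-2-enyl 6-(bromomethyl)-2,4-bis(methoxymethoxy)-3-methylbenzoate
Conditions: CBr4 (1.2 equiv), PPh3 (1.25 equiv), CH2Cl2, 0 °C; short silica plug, stored cold and used promptly
Reagents that add atoms: carbon tetrabromide, BrC(Br)(Br)Br
Why: The Appel reaction converts the primary benzylic alcohol to the bromide under neutral conditions that spare the MOM ethers and the allyl ester, and both ring oxygens lie meta to the benzylic carbon, so the bromide should not ionise readily.

Step 6
Reactants: 11 atranol (2,6-dihydroxy-4-methylbenzaldehyde)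
Product: 13 2,6-bis(methoxymethoxy)-4-methylbenzaldehyde, via disodium diphenoxide 12 (not isolated)
Conditions: NaH (2.4 equiv), DMF, 0 °C; MOMCl (2.5 equiv), 0 °C to rt
Reagents that add atoms: chloromethyl methyl ether (MOMCl), COCCl
Why: Complete deprotonation with NaH breaks the O–H···O=C hydrogen bonds that make such phenols slow to react with amine bases, so Williamson-type alkylation should reach both oxygens.

Step 7
Reactants: 13 2,6-bis(methoxymethoxy)-4-methylbenzaldehyde
Product: 14 2-[2,6-bis(methoxymethoxy)-4-methylphenyl]-1,3-dioxolane
Conditions: Me3SiOCH2CH2OSiMe3 (1.5 equiv), Me3SiOTf (5 mol %), CH2Cl2, −78 to −30 °C; pyridine quench; Et3N-washed silica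
Reagents that add atoms: 1,2-bis(trimethylsilyloxy)ethane, C[Si](C)(C)OCCO[Si](C)(C)C
Why: The Noyori acetalisation is aprotic, runs at low temperature and is driven by formation of the disiloxane, so the aryl MOM ethers, which would not survive a hot glycol/p-TsOH Dean–Stark procedure, should be retained.

Step 8
Reactants: 14 2-[2,6-bis(methoxymethoxy)-4-methylphenyl]-1,3-dioxolane; 4 carbon dioxide; 10 prop-2-enyl 6-(bromomethyl)-2,4-bis(methoxymethoxy)-3-methylbenzoate
Product: 17 prop-2-enyl 6-({[3-(1,3-dioxolan-2-yl)-2,4-bis(methoxymethoxy)-6-methylbenzoyl]oxy}methyl)-2,4-bis(methoxymethoxy)-3-methylbenzoate (fully protected alectorialic acid), via aryllithium 15 (not isolated), via lithium carboxylate 16 (not isolated)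
Conditions: 14 (1.2 equiv), n-BuLi (1.1 equiv), THF, 0 °C, 1.5 h; dry CO2 (g), −78 °C to rt; Ar purge; DMF, 10 (1.0 equiv), Bu4NI (10 mol %), rt to 40 °C; Et3N-washed silica
Reagents that add atoms: carbon dioxide 4, O=C=O
Why: n-BuLi binds to an OMOM oxygen of 14 and removes the neighbouring ring proton, the one lying between that OMOM group and the methyl group, to give aryllithium 15; 15 adds to CO2 and so forms the ring A C1–carboxyl bond (16), and once excess CO2 is purged and DMF loosens the lithium ion pair, the carboxylate oxygen displaces bromide from the benzylic CH2 of 10 by SN2 and forms the O–CH2 bond. The closest known reaction type is directed ortho-metalation/carboxylation with esterification of the crude lithium carboxylate in the same flask by a reactive alkyl halide in a dipolar aprotic cosolvent. No ring is closed and no stereocentre is made. Site selectivity of the metalation is the one selectivity needed: the mirror plane of 14 makes its two free ring positions the same, the methyl group has no ortho directing group that would favour lateral metalation, and the acetal C–H, pressed into the ring plane by the two ortho OMOM groups, lacks benzylic overlap and should be the slower acid at 0 °C. Chemoselectivity in the alkylation is secured by keeping 14 in slight excess over n-BuLi and leaving out TMEDA, so that neither pentanoate nor a tertiary amine competes for 10, whose allyl ester meets only a carboxylate and never an organolithium. Because the new ester bond is made at the remote carboxylate oxygen, the di-ortho-substituted acid needs no acyl activation, and the bromomethyl partner carries no hydroxyl that could close to a phthalide.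

Step 9
Reactants: 17 fully protected alectorialic acid (allyl ester)
Product: 18 6-({[3-(1,3-dioxolan-2-yl)-2,4-bis(methoxymethoxy)-6-methylbenzoyl]oxy}methyl)-2,4-bis(methoxymethoxy)-3-methylbenzoic acid
Conditions: Pd(PPh3)4 (5 mol %), morpholine (3 equiv), THF, 0 °C to rt; cold pH 4–5 buffer wash; crude product taken on
Reagents that add atoms: none
Why: In this Tsuji–Trost-type deallylation zerovalent palladium ionises only the allyl–oxygen bond and morpholine traps the π-allyl complex, while the benzylic ester and all the acetals are inert and the still masked aldehyde cannot condense with the amine.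

Step 10
Reactants: 18 the tetra-MOM dioxolane acid
Product: 19 alectorialic acid, 6-{[(3-formyl-2,4-dihydroxy-6-methylbenzoyl)oxy]methyl}-2,4-dihydroxy-3-methylbenzoic acid
Conditions: 2 M aq HCl/THF (1:3), rt to 35 °C, N2; EtOAc extraction, crystallisation
Reagents that add atoms: water, O
Why: All five protecting groups are O,O-acetals that undergo acid-catalysed acetal hydrolysis through oxocarbenium ions in dilute aqueous acid, whereas the di-ortho-substituted benzyl ester is shielded against acyl–oxygen hydrolysis and its benzylic carbon (oxygens meta, carboxyl ortho) does not ionise readily.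

## Compound list

| No. | Name | SMILES | Role |
|---|---|---|---|
| 1 | 3,5-dihydroxy-4-methylbenzoic acid | Cc1c(O)cc(cc1O)C(=O)O | starting material |
| 2 | methoxymethyl 3,5-bis(methoxymethoxy)-4-methylbenzoate | COCOC(=O)c1cc(OCOC)c(C)c(OCOC)c1 | intermediate |
| 3 | [3,5-bis(methoxymethoxy)-4-methylphenyl]methanol | OCc1cc(OCOC)c(C)c(OCOC)c1 | intermediate |
| 4 | carbon dioxide | O=C=O | starting material |
| 5 | lithium [2-lithio-3,5-bis(methoxymethoxy)-4-methylphenyl]methanolate | [Li]OCc1cc(OCOC)c(C)c(OCOC)c1[Li] | intermediate |
| 6 | 6-(hydroxymethyl)-2,4-bis(methoxymethoxy)-3-methylbenzoic acid | OCc1cc(OCOC)c(C)c(OCOC)c1C(=O)O | intermediate |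
| 7 | 5,7-bis(methoxymethoxy)-6-methyl-2-benzofuran-1(3H)-one | O=C1OCc2cc(OCOC)c(C)c(OCOC)c12 | intermediate |
| 8 | potassium 6-(hydroxymethyl)-2,4-bis(methoxymethoxy)-3-methylbenzoate | [K+].[O-]C(=O)c1c(CO)cc(OCOC)c(C)c1OCOC | intermediate |
| 9 | prop-2-enyl 6-(hydroxymethyl)-2,4-bis(methoxymethoxy)-3-methylbenzoate | C=CCOC(=O)c1c(CO)cc(OCOC)c(C)c1OCOC | intermediate |
| 10 | prop-2-enyl 6-(bromomethyl)-2,4-bis(methoxymethoxy)-3-methylbenzoate | C=CCOC(=O)c1c(CBr)cc(OCOC)c(C)c1OCOC | intermediate |
| 11 | atranol (2,6-dihydroxy-4-methylbenzaldehyde) | Cc1cc(O)c(C=O)c(O)c1 | starting material |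
| 12 | disodium 2-formyl-5-methylbenzene-1,3-diolate | Cc1cc([O-])c(C=O)c([O-])c1.[Na+].[Na+] | intermediate |
| 13 | 2,6-bis(methoxymethoxy)-4-methylbenzaldehyde | Cc1cc(OCOC)c(C=O)c(OCOC)c1 | intermediate |
| 14 | 2-[2,6-bis(methoxymethoxy)-4-methylphenyl]-1,3-dioxolane | Cc1cc(OCOC)c(C2OCCO2)c(OCOC)c1 | intermediate |
| 15 | [3-(1,3-dioxolan-2-yl)-2,4-bis(methoxymethoxy)-6-methylphenyl]lithium | [Li]c1c(C)cc(OCOC)c(C2OCCO2)c1OCOC | intermediate |
| 16 | lithium 3-(1,3-dioxolan-2-yl)-2,4-bis(methoxymethoxy)-6-methylbenzoate | [Li+].[O-]C(=O)c1c(C)cc(OCOC)c(C2OCCO2)c1OCOC | intermediate |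
| 17 | prop-2-enyl 6-({[3-(1,3-dioxolan-2-yl)-2,4-bis(methoxymethoxy)-6-methylbenzoyl]oxy}methyl)-2,4-bis(methoxymethoxy)-3-methylbenzoate | C=CCOC(=O)c1c(COC(=O)c2c(C)cc(OCOC)c(C3OCCO3)c2OCOC)cc(OCOC)c(C)c1OCOC | intermediate |
| 18 | 6-({[3-(1,3-dioxolan-2-yl)-2,4-bis(methoxymethoxy)-6-methylbenzoyl]oxy}methyl)-2,4-bis(methoxymethoxy)-3-methylbenzoic acid | OC(=O)c1c(COC(=O)c2c(C)cc(OCOC)c(C3OCCO3)c2OCOC)cc(OCOC)c(C)c1OCOC | intermediate |
| 19 | alectorialic acid | Cc1cc(O)c(C=O)c(O)c1C(=O)OCc1cc(O)c(C)c(O)c1C(=O)O | target |

Total step count: 10. Longest linear sequence: 8 (steps 1–5, then 8, 9 and 10).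

## Steps most likely to fail

**Step 8.**
- Risk: Metalation at the hindered site may be incomplete. The base may instead attack the acetal C–H, with fragmentation of the dioxolane. The tightly ion-paired lithium carboxylate may also alkylate so slowly that the bromide decays first.
- Fallback: It sets out from 14. Electrophilic bromination with NBS (MeCN, NaHCO3, 0 °C) should occur ortho to one OMOM and para to the other. The symmetry allows only one monobromide, 2-[3-bromo-2,6-bis(methoxymethoxy)-4-methylphenyl]-1,3-dioxolane F1. Bromine–lithium exchange with n-BuLi in THF at −78 °C gives the same aryllithium 15 within minutes, at a temperature where deprotonation cannot compete. CO2 capture and careful acidification to pH 5 (NaH2PO4) allow isolation of 3-(1,3-dioxolan-2-yl)-2,4-bis(methoxymethoxy)-6-methylbenzoic acid F2. Its caesium salt (Cs2CO3, DMF, rt) is alkylated with 10 in a separate operation. The route is rejoined at 17.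

**Step 10.**
- Risk: The last MOM ether, on C4' of ring B, has no adjacent carbonyl and may leave slowly, prolonging the acid exposure. During that time the free ring B carboxyl may displace the ring A carboxylate at the benzylic CH2, breaking the link between the rings. The β-resorcylic acid may also decarboxylate.
- Fallback: It sets out from 17 and reverses the order of the two deprotections. Aqueous HCl/THF is applied while the ring B carboxyl is still blocked and cannot act as an internal nucleophile. This gives prop-2-enyl 6-{[(3-formyl-2,4-dihydroxy-6-methylbenzoyl)oxy]methyl}-2,4-dihydroxy-3-methylbenzoate F3. The allyl group is then removed last under near-neutral conditions with Pd(PPh3)4 and sodium p-toluenesulfinate in THF/MeOH at rt. This scavenger cannot condense with the free aldehyde. Mild acidification follows. The route is rejoined at 19.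

**Step 4** (and the handling of 9 up to step 5).
- Risk: The hydroxymethyl benzoate may re-lactonise with loss of allyl alcohol during alkylation, work-up or chromatography.
- Fallback: It sets out from 3 and never passes through a hydroxymethyl benzoate.
  - Mesylation (MsCl, Et3N, CH2Cl2, 0 °C) and displacement with Me2NH in THF give 1-[3,5-bis(methoxymethoxy)-4-methylphenyl]-N,N-dimethylmethanamine F4.
  - Directed ortho-metalation follows (n-BuLi, THF, 0 °C), with CH2NMe2 and OMOM cooperating on the position between them. Inverse addition to allyl chloroformate at −78 °C gives prop-2-enyl 6-[(dimethylamino)methyl]-2,4-bis(methoxymethoxy)-3-methylbenzoate F5.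
  - A von Braun-type cleavage of the benzylic C–N bond with more allyl chloroformate (K2CO3, toluene, rt to 60 °C) gives prop-2-enyl 6-(chloromethyl)-2,4-bis(methoxymethoxy)-3-methylbenzoate F6.
  - F6 replaces 10 in step 8 with NaI added (Finkelstein activation in the flask). The route is rejoined at 17.

## Further compounds

F1 | step 8 | 2-[3-bromo-2,6-bis(methoxymethoxy)-4-methylphenyl]-1,3-dioxolane | Cc1cc(OCOC)c(C2OCCO2)c(OCOC)c1Br
F2 | step 8 | 3-(1,3-dioxolan-2-yl)-2,4-bis(methoxymethoxy)-6-methylbenzoic acid | Cc1cc(OCOC)c(C2OCCO2)c(OCOC)c1C(=O)O
F3 | step 10 | prop-2-enyl 6-{[(3-formyl-2,4-dihydroxy-6-methylbenzoyl)oxy]methyl}-2,4-dihydroxy-3-methylbenzoate | C=CCOC(=O)c1c(COC(=O)c2c(C)cc(O)c(C=O)c2O)cc(O)c(C)c1O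
F4 | step 4 | 1-[3,5-bis(methoxymethoxy)-4-methylphenyl]-N,N-dimethylmethanamine | CN(C)Cc1cc(OCOC)c(C)c(OCOC)c1
F5 | step 4 | prop-2-enyl 6-[(dimethylamino)methyl]-2,4-bis(methoxymethoxy)-3-methylbenzoate | C=CCOC(=O)c1c(CN(C)C)cc(OCOC)c(C)c1OCOC
F6 | step 4 | prop-2-enyl 6-(chloromethyl)-2,4-bis(methoxymethoxy)-3-methylbenzoate | C=CCOC(=O)c1c(CCl)cc(OCOC)c(C)c1OCOC
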